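The plan cuts the C4–C15 bond and traces C15 back to a silicon atom held on O6. In the trans-decalin, the equatorial 6α-oxygen of ring B and the equatorial C15 on C4 of ring A point the same way on either side of C5. They are close enough for one silicon atom to span them. Radical closure of a bromomethylsilyl ether onto the C4=C5 alkene forms C4–C15 and then C5–H. This fixes C4, C5 and the trans ring fusion in one operation and leaves a C–Si bond that peroxide converts into C15–OH. The precursor is a 10β-methyl-Δ4-octalin with 1β-silyloxy, 6α-(bromomethyl)dimethylsilyloxy and equatorial 7β-benzyloxy groups, made from (R)-Wieland–Miescher ketone.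

Key step: step 8

Remark: eudesmane numbering is used for all bicyclic compounds (ring A = C1–C5, C10; ring B = C5–C10; methyl on C10; C15 on C4; C11–C13 on C7). α is the face opposite the C10 methyl group.
Remark: the target is taken in the open 6-hydroxy-12-acid and 6-hydroxy-15-aldehyde form that its SMILES shows, so O6 is freed only in the last step and the final work-up stays cold and near pH 5–6.

Step 1
Reactants: 1 (R)-(−)-Wieland–Miescher ketone
Product: 2 1β-hydroxy-10β-methyl-Δ5-octalin-7-one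
Conditions: NaBH4 (0.3 equiv), EtOH, −10 °C
Reagents that add atoms: none
Why: Chemoselective borohydride reduction: the saturated C1 ketone is more electrophilic than the conjugated C7 ketone, and hydride arrives on the α face, away from the angular methyl group, which sets the equatorial 1β-alcohol.

Step 2
Reactants: 2 1β-hydroxy-10β-methyl-Δ5-octalin-7-one
Product: 3 1β-(tert-butyldimethylsilyloxy)-10β-methyl-Δ5-octalin-7-one
Conditions: TBSCl, imidazole, DMF, 40 °C
Reagents that add atoms: tert-butyldimethylsilyl chloride, CC(C)(C)[Si](C)(C)Cl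
Why: Imidazole-promoted silylation of the hindered secondary alcohol gives an ether that withstands every later base, oxidant and radical step.

Step 3
Reactants: 3 1β-TBSO-10β-methyl-Δ5-octalin-7-one
Product: 4 1β-TBSO-10β-methyl-Δ5-octalin-7β-ol
Conditions: NaBH4, CeCl3·7H2O, MeOH, −20 °C
Reagents that add atoms: none
Why: Luche reduction gives clean 1,2-addition, and axial hydride delivery from the α face should give the pseudo-equatorial 7β-allylic alcohol (a temporary centre).

Step 4
Reactants: 4 1β-TBSO-10β-methyl-Δ5-octalin-7β-ol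
Product: 5 7β-benzyloxy-1β-TBSO-10β-methyl-Δ5-octalin
Conditions: NaH, BnBr, Bu4NI (cat.), THF/DMF, 0 °C → rt
Reagents that add atoms: benzyl bromide, BrCc1ccccc1
Why: Williamson etherification removes the hydroxyl-directing effect before epoxidation, and the benzyl ether stays equatorial so that it does not cover the α face and can later leave by hydrogenolysis.

Step 5
Reactants: 5 7β-benzyloxy-1β-TBSO-10β-methyl-Δ5-octalin
Product: 6 5α,6α-epoxide of 5
Conditions: mCPBA, NaHCO3, CH2Cl2, 0 °C
Reagents that add atoms: 3-chloroperoxybenzoic acid, OOC(=O)c1cccc(Cl)c1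
Why: Prilezhaev epoxidation: the C10 methyl group and the 7β-benzyloxy group both shield the β face of the trisubstituted C5=C6 alkene, so oxygen should arrive from the α face, which sets the 6α C–O bond for the rest of the route.

Step 6
Reactants: 6 5α,6α-epoxide
Product: 7 7β-benzyloxy-1β-TBSO-10β-methyl-Δ4-octalin-6α-ol
Conditions: TMPH, n-BuLi, toluene, 0 °C; Et2AlCl; then 6, 0 °C → rt; Rochelle salt work-up
Reagents that add atoms: none
Why: Aluminium-amide isomerization of an epoxide to an allylic alcohol: the Lewis-acidic reagent breaks the tertiary C5–O bond and its amide takes a neighbouring proton, which at C5 can only come from C4 because C10 is quaternary, so C4=C5 forms and the C6–O configuration is untouched.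

Step 7
Reactants: 7 Δ4-octalin-6α-ol; 8 (bromomethyl)chlorodimethylsilane
Product: 9 6α-[(bromomethyl)dimethylsilyl] ether of 7
Conditions: Et3N, DMAP (cat.), CH2Cl2, 0 °C; used after short filtration
Reagents that add atoms: (bromomethyl)chlorodimethylsilane 8, C[Si](C)(Cl)CBr
Why: Silyl ether formation with the small, reactive chlorosilane attaches the radical precursor to the only free hydroxyl group.

Step 8
Reactants: 9 6α-[(bromomethyl)dimethylsilyl] ether
Product: 10 tricyclic oxasilinane: trans-decalin (5α-H, 10β-Me) bridged O6–SiMe2–C15H2–C4 (4α-CH2, 4β-H), 7β-OBn, 1β-OTBS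
Conditions: Bu3SnH (syringe pump), AIBN (cat.), PhH (0.01 M), reflux
Reagents that add atoms: none
Why: The stannyl radical should abstract bromine from 9 to give a nucleophilic α-silylmethyl radical that adds to C4 of C4=C5, and the tertiary C5 radical is then quenched by Bu3SnH, which carries the chain. This is a Nishiyama–Stork silicon-tethered cyclization of a (bromomethyl)dimethylsilyl allyl ether, the class in which a substituent on the proximal alkene carbon diverts closure from 5-exo to 6-endo. The only ring formed, the 1,2-oxasilinane O6–Si–C15–C4–C5–C6, closes 6-endo-trig through a chair-like transition state that the long Si–O and Si–C bonds make reachable. C4 is controlled by the tether: the ring-locked equatorial O6 lies just under the alkene plane, so C15 meets the α lobe at C4, whereas β attack would put C15 syn-axial to the C10 methyl group. C5 is controlled in the hydrogen transfer: the stannane approaches the α face, anti to the adjacent axial methyl group, which gives the all-chair trans-fused tricycle. The step needs endo regiochemistry, α delivery at both carbons and closure faster than direct reduction, and these are secured by full substitution at C5, by the 6α-oxygen next to a non-shielding equatorial 7β-benzyloxy group, and by slow stannane addition at high dilution.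

Step 9
Reactants: 10 tricyclic oxasilinane
Product: 11 7β-benzyloxy-1β-TBSO-4α-(hydroxymethyl)-10β-methyl-trans-decalin-6α-ol (6α,15-diol)
Conditions: 30% H2O2, KF, KHCO3, THF/MeOH, 40 °C
Reagents that add atoms: hydrogen peroxide, OO
Why: Tamao oxidation: activated peroxide replaces the C15–Si bond by C15–O and hydrolyses the Si–O6 bond without touching any stereocentre, and TBS and benzyl ethers survive.

Step 10
Reactants: 11 6α,15-diol
Product: 12 7β-benzyloxy-1β,6α,15-tris(TBSO) trans-decalin
Conditions: TBSOTf, 2,6-lutidine, CH2Cl2, 0 °C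
Reagents that add atoms: tert-butyldimethylsilyl triflate, CC(C)(C)[Si](C)(C)OS(=O)(=O)C(F)(F)F
Why: Silyl triflate silylation is strong enough for the crowded 6α-hydroxyl and caps the primary one at the same time, which blocks later ring closure of O6 onto C15 or C12.

Step 11
Reactants: 12 benzyl ether
Product: 13 1β,6α,15-tris(TBSO) trans-decalin-7β-ol
Conditions: H2 (1 atm), Pd(OH)2/C, EtOAc, rt
Reagents that add atoms: none
Why: Catalytic hydrogenolysis of the benzyl ether is safe here because the molecule holds no alkene at this stage and silyl ethers are inert in ethyl acetate.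

Step 12
Reactants: 13 7β-ol
Product: 14 1β,6α,15-tris(TBSO) trans-decalin-7-one
Conditions: Dess–Martin periodinane, CH2Cl2, rt
Reagents that add atoms: none
Why: Dess–Martin oxidation under neutral conditions gives the α-silyloxy ketone, whose equatorial C6 substituent is already the stable epimer.

Step 13
Reactants: 14 7-ketone
Product: 16 7-triflyloxy-Δ7-ene (1β,6α,15-tris-OTBS), via potassium enolate 15 (not isolated)
Conditions: KHMDS, THF, −78 °C; Comins' reagent, −78 °C
Reagents that add atoms: N-(5-chloro-2-pyridyl)bis(trifluoromethanesulfonimide), FC(F)(F)S(=O)(=O)N(c1ccc(Cl)cn1)S(=O)(=O)C(F)(F)F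
Why: Kinetic enolate formation and O-sulfonylation: the bulky amide removes a proton from the C8 methylene rather than from the crowded C6 methine that bears the silyloxy group, and the pyridyl triflimide traps the enolate at low temperature.

Step 14
Reactants: 16 Δ7-enol triflate; 17 tributyl(1-ethoxyvinyl)stannane
Product: 19 7-acetyl-Δ7-ene (1β,6α,15-tris-OTBS), via ethoxydiene 18 (not isolated)
Conditions: Pd(PPh3)4 (cat.), LiCl, THF, reflux; then aq. oxalic acid, THF, rt
Reagents that add atoms: tributyl(1-ethoxyvinyl)stannane 17, CCCC[Sn](CCCC)(CCCC)C(=C)OCC; water, O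
Why: Stille coupling of the enol triflate with an acyl-anion equivalent, followed by mild enol ether hydrolysis, installs C11 and C13 as an acetyl group conjugated with C7=C8.

Step 15
Reactants: 19 7-acetyl-Δ7-ene
Product: 21 7β-acetyl-8α-hydroxy trans-decalin (7α-H; 1β,6α,15-tris-OTBS), via boronate 20 (not isolated)
Conditions: B2pin2, CuCl/Xantphos (cat.), NaOt-Bu (cat.), MeOH, THF, rt; then NaBO3·4H2O, THF/H2O, rt
Reagents that add atoms: bis(pinacolato)diboron (boron of 20 only), CC1(C)OB(OC1(C)C)B1OC(C)(C)C(C)(C)O1; sodium perborate, [Na+].[O-]OB=O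
Why: Copper-catalysed conjugate borylation then perborate oxidation with retention: the Cu–B species adds to C8 on the α face opposite the syn-axial C10 methyl group, and axial α protonation of the enolate, also the thermodynamic outcome, leaves the acetyl group equatorial, which sets C8 (α-O) and C7 (β-C).

Step 16
Reactants: 21 8α-hydroxy ketone
Product: 22 7β-acetyl-8α-(triethylsilyloxy) trans-decalin (1β,6α,15-tris-OTBS)
Conditions: TESCl, imidazole, CH2Cl2, 0 °C → rt
Reagents that add atoms: chlorotriethylsilane, CC[Si](Cl)(CC)CC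
Why: Mild silylation masks the aldol-type hydroxyl as a poor leaving group before strong base is used.

Step 17
Reactants: 22 methyl ketone
Product: 24 7β-[1-(triflyloxy)vinyl] compound (8α-OTES; 1β,6α,15-tris-OTBS), via potassium enolate 23 (not isolated)
Conditions: KHMDS, THF, −78 °C; Comins' reagent, −78 °C
Reagents that add atoms: N-(5-chloro-2-pyridyl)bis(trifluoromethanesulfonimide), FC(F)(F)S(=O)(=O)N(c1ccc(Cl)cn1)S(=O)(=O)C(F)(F)F
Why: Kinetic deprotonation takes place at the open methyl group and not at the flanked C7–H, and low-temperature triflation gives the 1,1-disubstituted enol triflate without β-elimination or C7 epimerization.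

Step 18
Reactants: 24 C11 enol triflate; 25 carbon monoxide
Product: 26 2-(trimethylsilyl)ethyl 11(13)-en-12-oate (8α-OTES; 1β,6α,15-tris-OTBS)
Conditions: CO (1 atm), Pd(OAc)2/dppf (cat.), Et3N, Me3SiCH2CH2OH, DMF, 50 °C
Reagents that add atoms: carbon monoxide 25, [C-]#[O+]; 2-(trimethylsilyl)ethanol, C[Si](C)(C)CCO
Why: Palladium-catalysed alkoxycarbonylation of the enol triflate inserts CO as C12 and delivers the acrylate directly as a fluoride-labile ester.

Step 19
Reactants: 26 fully silylated ester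
Product: 27 8α,15-diol (1β,6α-bis-OTBS; trimethylsilylethyl ester kept)
Conditions: HF·pyridine, pyridine, THF, 0 °C → rt
Reagents that add atoms: none
Why: Rate-selective desilylation: the triethylsilyl ether and the primary TBS ether leave much faster than the two crowded secondary TBS ethers, and the trimethylsilylethyl ester is inert to buffered HF·pyridine.

Step 20
Reactants: 27 8α,15-diol
Product: 28 8α-hydroxy-15-al (4α-CHO; 1β,6α-bis-OTBS)
Conditions: TEMPO (cat.), PhI(OAc)2, CH2Cl2, rt
Reagents that add atoms: none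
Why: Oxoammonium (TEMPO) oxidation distinguishes the primary C15 alcohol from the hindered secondary 8α-alcohol, stops at the aldehyde without water, and leaves the equatorial, stable C4 configuration.

Step 21
Reactants: 29 ethyl 2-(hydroxymethyl)acrylate
Product: 30 ethyl 2-[(tert-butyldimethylsilyloxy)methyl]acrylate
Conditions: TBSCl, imidazole, CH2Cl2, 0 °C → rt
Reagents that add atoms: tert-butyldimethylsilyl chloride, CC(C)(C)[Si](C)(C)Cl
Why: Routine silylation of the primary allylic alcohol prevents self-acylation in the coupling step.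

Step 22
Reactants: 30 silylated ethyl ester
Product: 31 2-[(tert-butyldimethylsilyloxy)methyl]acrylic acid
Conditions: LiOH, THF/H2O, 0 °C → rt; then 1 M HCl to pH 4
Reagents that add atoms: lithium hydroxide, [Li+].[OH-]
Why: Saponification of the unhindered ethyl ester is faster than conjugate addition of hydroxide, and the silyl ether tolerates the brief mild acidification.

Step 23
Reactants: 28 8α-hydroxy-15-al; 31 2-[(TBSO)methyl]acrylic acid
Product: 33 fully protected target (8α-acrylate ester; 1β,6α-bis-OTBS; trimethylsilylethyl ester), via mixed anhydride 32 (not isolated)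
Conditions: 31, 2,4,6-Cl3C6H2COCl, Et3N, toluene, rt; then 28, DMAP, toluene, rt
Reagents that add atoms: acid 31, C=C(CO[Si](C)(C)C(C)(C)C)C(=O)O; 2,4,6-trichlorobenzoyl chloride (atoms of 32 only), O=C(Cl)c1c(Cl)cc(Cl)cc1Cl
Why: Yamaguchi esterification through the mixed anhydride acylates the only free hydroxyl with retention at C8 under mild base, which cannot move the already equatorial 4α-aldehyde to a less stable epimer.

Step 24
Reactants: 33 fully protected target
Product: 34 target CNP0599450.1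
Conditions: TAS-F (excess), DMF/H2O, 0 °C → rt; pH 5.5 phosphate buffer, 0 °C
Reagents that add atoms: none
Why: Fluoride-induced global desilylation: the trimethylsilylethyl ester fragments first with loss of ethene to the unreactive carboxylate, so O6, freed later from its hindered silyl ether, finds no acyl acceptor, and the cold buffered work-up should give the open hydroxy acid.

Compound list
1 | (R)-(−)-Wieland–Miescher ketone, (8aR)-8a-methyl-3,4,8,8a-tetrahydronaphthalene-1,6(2H,7H)-dione | C[C@@]12CCC(=O)C=C1CCCC2=O | starting material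
2 | 1β-hydroxy-10β-methyl-Δ5-octalin-7-one, (4aR,5R)-5-hydroxy-4a-methyl-4,4a,5,6,7,8-hexahydronaphthalen-2(3H)-one | C1C[C@]2(C)C(=CC1=O)CCC[C@H]2O | intermediate
3 | 1β-TBSO-10β-methyl-Δ5-octalin-7-one | C1C[C@]2(C)C(=CC1=O)CCC[C@H]2O[Si](C)(C)C(C)(C)C | intermediate
4 | 1β-TBSO-10β-methyl-Δ5-octalin-7β-ol | C1C[C@]2(C)C(=C[C@@H]1O)CCC[C@H]2O[Si](C)(C)C(C)(C)C | intermediate
5 | 7β-benzyloxy-1β-TBSO-10β-methyl-Δ5-octalin | C1C[C@]2(C)C(=C[C@@H]1OCc3ccccc3)CCC[C@H]2O[Si](C)(C)C(C)(C)C | intermediate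
6 | 5α,6α-epoxy-7β-benzyloxy-1β-TBSO-10β-methyldecalin | C1C[C@]2(C)[C@]3(O[C@H]3[C@@H]1OCc4ccccc4)CCC[C@H]2O[Si](C)(C)C(C)(C)C | intermediate
7 | 7β-benzyloxy-1β-TBSO-10β-methyl-Δ4-octalin-6α-ol | C1C[C@]2(C)C([C@@H](O)[C@@H]1OCc3ccccc3)=CCC[C@H]2O[Si](C)(C)C(C)(C)C | intermediate
8 | (bromomethyl)chlorodimethylsilane | C[Si](C)(Cl)CBr | starting material
9 | 6α-[(bromomethyl)dimethylsilyloxy]-7β-benzyloxy-1β-TBSO-10β-methyl-Δ4-octalin (key-step precursor) | C1C[C@]2(C)C([C@@H](O[Si](C)(C)CBr)[C@@H]1OCc3ccccc3)=CCC[C@H]2O[Si](C)(C)C(C)(C)C | intermediate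
10 | trans-decalin with O6–SiMe2–C15 bridge (4α-CH2, 5α-H), 7β-OBn, 1β-OTBS (key-step product) | C1C[C@]2(C)[C@@H]([C@@H](O[Si](C)(C)C3)[C@@H]1OCc4ccccc4)[C@H]3CC[C@H]2O[Si](C)(C)C(C)(C)C | intermediate
11 | 6α,15-diol, 7β-OBn, 1β-OTBS | C1C[C@]2(C)[C@@H]([C@@H](O)[C@@H]1OCc3ccccc3)[C@H](CO)CC[C@H]2O[Si](C)(C)C(C)(C)C | intermediate
12 | 1β,6α,15-tris-OTBS, 7β-OBn trans-decalin | C1C[C@]2(C)[C@@H]([C@@H](O[Si](C)(C)C(C)(C)C)[C@@H]1OCc3ccccc3)[C@H](CO[Si](C)(C)C(C)(C)C)CC[C@H]2O[Si](C)(C)C(C)(C)C | intermediate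
13 | 1β,6α,15-tris-OTBS trans-decalin-7β-ol | C1C[C@]2(C)[C@@H]([C@@H](O[Si](C)(C)C(C)(C)C)[C@@H]1O)[C@H](CO[Si](C)(C)C(C)(C)C)CC[C@H]2O[Si](C)(C)C(C)(C)C | intermediate
14 | 1β,6α,15-tris-OTBS trans-decalin-7-one | C1C[C@]2(C)[C@@H]([C@@H](O[Si](C)(C)C(C)(C)C)C1=O)[C@H](CO[Si](C)(C)C(C)(C)C)CC[C@H]2O[Si](C)(C)C(C)(C)C | intermediate
15 | potassium Δ7-enolate of 14 | C1([O-])=CC[C@]2(C)[C@@H]([C@H]1O[Si](C)(C)C(C)(C)C)[C@H](CO[Si](C)(C)C(C)(C)C)CC[C@H]2O[Si](C)(C)C(C)(C)C.[K+] | intermediate (not isolated)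
16 | 7-triflyloxy-Δ7-ene | C1(OS(=O)(=O)C(F)(F)F)=CC[C@]2(C)[C@@H]([C@H]1O[Si](C)(C)C(C)(C)C)[C@H](CO[Si](C)(C)C(C)(C)C)CC[C@H]2O[Si](C)(C)C(C)(C)C | intermediate
17 | tributyl(1-ethoxyvinyl)stannane | CCCC[Sn](CCCC)(CCCC)C(=C)OCC | starting material
18 | 7-(1-ethoxyvinyl)-Δ7-ene | C1(C(=C)OCC)=CC[C@]2(C)[C@@H]([C@H]1O[Si](C)(C)C(C)(C)C)[C@H](CO[Si](C)(C)C(C)(C)C)CC[C@H]2O[Si](C)(C)C(C)(C)C | intermediate (not isolated)
19 | 7-acetyl-Δ7-ene | C1(C(C)=O)=CC[C@]2(C)[C@@H]([C@H]1O[Si](C)(C)C(C)(C)C)[C@H](CO[Si](C)(C)C(C)(C)C)CC[C@H]2O[Si](C)(C)C(C)(C)C | intermediate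
20 | 7β-acetyl-8α-(pinacolatoboryl) trans-decalin | B3(OC(C)(C)C(C)(C)O3)[C@H]1C[C@]2(C)[C@@H]([C@@H](O[Si](C)(C)C(C)(C)C)[C@@H]1C(C)=O)[C@H](CO[Si](C)(C)C(C)(C)C)CC[C@H]2O[Si](C)(C)C(C)(C)C | intermediate (not isolated)
21 | 7β-acetyl-8α-hydroxy trans-decalin | O[C@H]1C[C@]2(C)[C@@H]([C@@H](O[Si](C)(C)C(C)(C)C)[C@@H]1C(C)=O)[C@H](CO[Si](C)(C)C(C)(C)C)CC[C@H]2O[Si](C)(C)C(C)(C)C | intermediate
22 | 7β-acetyl-8α-OTES trans-decalin | CC[Si](CC)(CC)O[C@H]1C[C@]2(C)[C@@H]([C@@H](O[Si](C)(C)C(C)(C)C)[C@@H]1C(C)=O)[C@H](CO[Si](C)(C)C(C)(C)C)CC[C@H]2O[Si](C)(C)C(C)(C)C | intermediate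
23 | potassium C11=C13 enolate of 22 | CC[Si](CC)(CC)O[C@H]1C[C@]2(C)[C@@H]([C@@H](O[Si](C)(C)C(C)(C)C)[C@@H]1C(=C)[O-])[C@H](CO[Si](C)(C)C(C)(C)C)CC[C@H]2O[Si](C)(C)C(C)(C)C.[K+] | intermediate (not isolated)
24 | 7β-[1-(triflyloxy)vinyl] compound | CC[Si](CC)(CC)O[C@H]1C[C@]2(C)[C@@H]([C@@H](O[Si](C)(C)C(C)(C)C)[C@@H]1C(=C)OS(=O)(=O)C(F)(F)F)[C@H](CO[Si](C)(C)C(C)(C)C)CC[C@H]2O[Si](C)(C)C(C)(C)C | intermediate
25 | carbon monoxide | [C-]#[O+] | starting material
26 | 2-(trimethylsilyl)ethyl 11(13)-en-12-oate, 8α-OTES, 1β,6α,15-tris-OTBS | CC[Si](CC)(CC)O[C@H]1C[C@]2(C)[C@@H]([C@@H](O[Si](C)(C)C(C)(C)C)[C@@H]1C(=C)C(=O)OCC[Si](C)(C)C)[C@H](CO[Si](C)(C)C(C)(C)C)CC[C@H]2O[Si](C)(C)C(C)(C)C | intermediate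
27 | 8α,15-diol, 1β,6α-bis-OTBS, trimethylsilylethyl ester | O[C@H]1C[C@]2(C)[C@@H]([C@@H](O[Si](C)(C)C(C)(C)C)[C@@H]1C(=C)C(=O)OCC[Si](C)(C)C)[C@H](CO)CC[C@H]2O[Si](C)(C)C(C)(C)C | intermediate
28 | 8α-hydroxy-15-al, 1β,6α-bis-OTBS, trimethylsilylethyl ester | O[C@H]1C[C@]2(C)[C@@H]([C@@H](O[Si](C)(C)C(C)(C)C)[C@@H]1C(=C)C(=O)OCC[Si](C)(C)C)[C@H](C=O)CC[C@H]2O[Si](C)(C)C(C)(C)C | intermediate
29 | ethyl 2-(hydroxymethyl)acrylate | C=C(CO)C(=O)OCC | starting material
30 | ethyl 2-[(TBSO)methyl]acrylate | C=C(CO[Si](C)(C)C(C)(C)C)C(=O)OCC | intermediate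
31 | 2-[(TBSO)methyl]acrylic acid | C=C(CO[Si](C)(C)C(C)(C)C)C(=O)O | intermediate
32 | mixed anhydride of 31 and 2,4,6-trichlorobenzoic acid | C=C(CO[Si](C)(C)C(C)(C)C)C(=O)OC(=O)c1c(Cl)cc(Cl)cc1Cl | intermediate (not isolated)
33 | fully protected target | C=C(CO[Si](C)(C)C(C)(C)C)C(=O)O[C@H]1C[C@]2(C)[C@@H]([C@@H](O[Si](C)(C)C(C)(C)C)[C@@H]1C(=C)C(=O)OCC[Si](C)(C)C)[C@H](C=O)CC[C@H]2O[Si](C)(C)C(C)(C)C | intermediate
34 | CNP0599450.1: 1β,6α-dihydroxy-8α-[2-(hydroxymethyl)acryloyloxy]-15-oxoeudesm-11(13)-en-12-oic acid | C=C(CO)C(=O)O[C@H]1C[C@]2(C)[C@@H]([C@@H](O)[C@@H]1C(=C)C(=O)O)[C@H](C=O)CC[C@H]2O | target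

Total step count: 24. Longest linear sequence: 22 (steps 1–20, 23, 24).

Steps most likely to fail

Step 8. The primary radical may be reduced before it closes, or hydrogen may reach C5 from the β face and erode the trans fusion. The fallback builds the same two centres by a concerted syn addition instead of a radical chain.
- It sets out from 7, which is silylated with TBSOTf and 2,6-lutidine to the 6-O-TBS ether F1.
- Hydroboration with BH3·THF from the α face, followed by pinacol, should give the 4α-boronate F2. The syn addition places boron on C4 and hydrogen on C5, both α.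
- Matteson homologation with chloromethyllithium (BrCH2Cl, n-BuLi, −78 °C) inserts C15 with retention and gives the 4α-(borylmethyl) compound F3.
- Sodium perborate converts F3 into the 15-alcohol F4.
- TBSCl and imidazole bring the sequence back to the route at 12.

Step 24. The two hindered secondary silyl groups may leave slowly under basic fluoride. That would leave time for conjugate addition to the acrylates or for closure of O6 onto C12 during work-up. The fallback splits the unmasking into two orthogonal events.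
- It sets out from 33. Acetic-acid-buffered TBAF in THF at 0 °C cleaves only the trimethylsilylethyl ester and the primary silyl ether, giving the 1,6-bis-O-TBS acid F8 while O6 is still blocked.
- Pyridine-buffered HF·pyridine then removes the two secondary silyl ethers under non-basic conditions and arrives at 34.

Step 6. The reagent may remove the proton at C7 instead of C4, or Lewis acid may induce a hydride or methyl shift at C5. Either would divert the epoxide. The fallback replaces epoxide isomerization by dihydroxylation and dehydration.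
- It sets out from 5. OsO4 (cat.) with NMO should add from the α face to give the 5α,6α-diol F5.
- Ac2O and pyridine acylate only the secondary hydroxyl, giving the 6-acetate F6.
- Burgess reagent in warm toluene removes the tertiary 5α-hydroxyl by syn elimination. Only C4–Hα can take part, because C6–H is β and C10 bears no hydrogen. This gives the Δ4 6α-acetate F7.
- K2CO3 in MeOH returns to the route at 7.

Further compounds
F1 | step 8 | 6α-TBSO-7β-benzyloxy-1β-TBSO-10β-methyl-Δ4-octalin | C1C[C@]2(C)C([C@@H](O[Si](C)(C)C(C)(C)C)[C@@H]1OCc3ccccc3)=CCC[C@H]2O[Si](C)(C)C(C)(C)C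
F2 | step 8 | 4α-(pinacolatoboryl)-5α-H trans-decalin, 6α-OTBS, 7β-OBn, 1β-OTBS | C1C[C@]2(C)[C@@H]([C@@H](O[Si](C)(C)C(C)(C)C)[C@@H]1OCc3ccccc3)[C@H](B4OC(C)(C)C(C)(C)O4)CC[C@H]2O[Si](C)(C)C(C)(C)C
F3 | step 8 | 4α-[(pinacolatoboryl)methyl] trans-decalin, 6α-OTBS, 7β-OBn, 1β-OTBS | C1C[C@]2(C)[C@@H]([C@@H](O[Si](C)(C)C(C)(C)C)[C@@H]1OCc3ccccc3)[C@H](CB4OC(C)(C)C(C)(C)O4)CC[C@H]2O[Si](C)(C)C(C)(C)C
F4 | step 8 | 4α-(hydroxymethyl) trans-decalin, 6α-OTBS, 7β-OBn, 1β-OTBS | C1C[C@]2(C)[C@@H]([C@@H](O[Si](C)(C)C(C)(C)C)[C@@H]1OCc3ccccc3)[C@H](CO)CC[C@H]2O[Si](C)(C)C(C)(C)C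
F5 | step 6 | 5α,6α-diol, 7β-OBn, 1β-OTBS | C1C[C@]2(C)[C@@](O)([C@@H](O)[C@@H]1OCc3ccccc3)CCC[C@H]2O[Si](C)(C)C(C)(C)C
F6 | step 6 | 6α-acetoxy-5α-ol, 7β-OBn, 1β-OTBS | C1C[C@]2(C)[C@@](O)([C@@H](OC(C)=O)[C@@H]1OCc3ccccc3)CCC[C@H]2O[Si](C)(C)C(C)(C)C
F7 | step 6 | 6α-acetoxy-7β-benzyloxy-1β-TBSO-10β-methyl-Δ4-octalin | C1C[C@]2(C)C([C@@H](OC(C)=O)[C@@H]1OCc3ccccc3)=CCC[C@H]2O[Si](C)(C)C(C)(C)C
F8 | step 24 | 1β,6α-bis-O-TBS ether of the target (free 12-acid, free side-chain hydroxyl) | C=C(CO)C(=O)O[C@H]1C[C@]2(C)[C@@H]([C@@H](O[Si](C)(C)C(C)(C)C)[C@@H]1C(=C)C(=O)O)[C@H](C=O)CC[C@H]2O[Si](C)(C)C(C)(C)C
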